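**Plan**

Retrosynthesis: the bond from C5' of ring B to the prenyl CH2 is cut first (Stille coupling at an aryl bromide). Ring C is then opened at O1–C2 and at C3–C1', which leads back to a 2'-hydroxychalcone with ring B still on the β-carbon, and last the chalcone Cα=Cβ bond is cut (Claisen–Schmidt).
Enabling feature: ring B is bonded to C3 and not C2 of the pyranone ring C, so the C3–C1' bond is the one a 1,2-aryl shift along a C6–C3–C6 chalcone chain creates.
Forward: rings A and B are bought as an acetophenone and a bromobenzaldehyde, MOM-protected and joined into the chalcone chain. Tl(NO3)3 then moves ring B and HCl closes ring C, the only ring that is built. Acetylation, prenylation at the bromide and deacetylation finish the synthesis.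
Stereochemistry: the target has no stereocentre and its prenyl alkene has no E/Z isomerism. The E-geometry of the chalcone comes from thermodynamic control and is consumed in the rearrangement.

Key step: step 4

Remark: the three building blocks that enter in steps 1, 2 and 6 are taken as purchasable, and bromine is carried as a placeholder for the prenyl group because a prenyl alkene would not survive trivalent thallium.

**Route**

Step 1
Reactants: 1 1-(2,6-dihydroxy-4-methoxyphenyl)ethanone (2',6'-dihydroxy-4'-methoxyacetophenone)
Product: 2 1-[2-hydroxy-4-methoxy-6-(methoxymethoxy)phenyl]ethanone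
Conditions: MOMCl (1.2 equiv), iPr2NEt (1.5 equiv), CH2Cl2, 0 °C → rt
Reagents that add atoms: chloromethyl methyl ether (MOMCl), COCCl
Why: Williamson-type MOM etherification with an amine base should stop after one alkylation, because the remaining phenol is then locked in a strong hydrogen bond to the ketone carbonyl and is too weak a nucleophile under these conditions.

Step 2
Reactants: 3 5-bromo-2,4-dihydroxybenzaldehyde
Product: 4 5-bromo-2,4-bis(methoxymethoxy)benzaldehyde
Conditions: MOMCl (3 equiv), iPr2NEt (4 equiv), CH2Cl2, 0 °C → rt
Reagents that add atoms: chloromethyl methyl ether (MOMCl), COCCl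
Why: Exhaustive MOM etherification (Williamson-type O-alkylation) with excess reagent should also capture the 2-OH, whose hydrogen bond to the formyl group is weaker than one to a ketone, and gives an aldehyde without acidic protons for the basic condensation.

Step 3
Reactants: 2 1-[2-hydroxy-4-methoxy-6-(methoxymethoxy)phenyl]ethanone; 4 5-bromo-2,4-bis(methoxymethoxy)benzaldehyde
Product: 5 (E)-3-[5-bromo-2,4-bis(methoxymethoxy)phenyl]-1-[2-hydroxy-4-methoxy-6-(methoxymethoxy)phenyl]prop-2-en-1-one
Conditions: KOH (aq, excess), EtOH, 0 °C → rt; then dilute HCl to pH 6 at 0 °C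
Reagents that add atoms: none
Why: Claisen–Schmidt (crossed aldol) condensation, in which the methyl ketone enolate adds to the non-enolisable aldehyde and E1cB loss of hydroxide gives the conjugated E-enone as the thermodynamic product, while strong base keeps the chalcone open as its phenoxide and suppresses closure to the flavanone.

Step 4
Reactants: 5 (E)-3-[5-bromo-2,4-bis(methoxymethoxy)phenyl]-1-[2-hydroxy-4-methoxy-6-(methoxymethoxy)phenyl]prop-2-en-1-one
Product: 7 3-(5-bromo-2,4-dihydroxyphenyl)-5-hydroxy-7-methoxychromen-4-one, via rearranged β-keto dimethyl acetal 6 (not isolated)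
Conditions: Tl(NO3)3·3H2O (1.1 equiv), MeOH/HC(OMe)3 (co-solvent), 0 °C → rt; TlNO3 filtered off, crude 6 taken on; then 10% aq HCl, MeOH, 60 °C
Reagents that add atoms: methanol, CO (its methoxy groups stand only in intermediate 6; product 7 keeps no atom of any reagent)
Why: Methanol and trivalent thallium add across the enone of 5 (OMe at the β-carbon, Tl at the α-carbon); as the weak C–Tl bond ionises with loss of monovalent thallium, the 2,4-dialkoxyaryl ring bridges as a phenonium ion and moves from the β- to the α-carbon (the future C3–C1' bond), and methanol traps the β-carbon as the dimethyl acetal of 6. Hot methanolic HCl then ionises this acetal to an oxocarbenium ion, the ring A phenol closes ring C by a 6-exo-trig attack of oxygen on that carbon (O1–C2), methanol is eliminated to give the 4-pyranone and the three MOM ethers are methanolysed. The closest known reaction type is the Tl(NO3)3-mediated oxidative 1,2-aryl migration of 2'-hydroxychalcones, followed by acid cyclisation of the resulting 3,3-dimethoxy-2-arylpropan-1-ones to isoflavones. No stereocentre remains, since the one at C-2 of 6 is racemic and is erased when that carbon becomes trigonal C3. The step needs aryl migration to win over aurone or flavone formation and over oxidation elsewhere: the oxygen donors para and ortho to the migrating carbon give ring B a high migratory aptitude, the acetal-forming medium captures the cation, the ring A phenol is tied up in its hydrogen bond to the carbonyl, and bromine, unlike a prenyl alkene, is inert to oxythallation. Closure by the already free ring A phenol should be faster than unmasking of the ring B 2-OH, which avoids a five-ring closure onto the acetal, and because ring A is symmetric about the axis through its acyl-bearing and methoxy-bearing carbons, either ortho oxygen leads to the same isoflavone.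

Step 5
Reactants: 7 3-(5-bromo-2,4-dihydroxyphenyl)-5-hydroxy-7-methoxychromen-4-one
Product: 8 3-(2,4-diacetoxy-5-bromophenyl)-7-methoxy-4-oxo-4H-chromen-5-yl acetate
Conditions: Ac2O (excess), pyridine, DMAP (cat.), rt
Reagents that add atoms: acetic anhydride, CC(=O)OC(C)=O
Why: Pyridine/DMAP-catalysed O-acetylation (nucleophilic acyl transfer) should mask all three phenols, the chelated 5-OH included, so that the bromide sits on a less electron-rich ring and no acidic proton interferes with oxidative addition or the tin reagent.

Step 6
Reactants: 8 3-(2,4-diacetoxy-5-bromophenyl)-7-methoxy-4-oxo-4H-chromen-5-yl acetate; 9 tributyl(3-methylbut-2-enyl)stannane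
Product: 10 3-[2,4-diacetoxy-5-(3-methylbut-2-enyl)phenyl]-7-methoxy-4-oxo-4H-chromen-5-yl acetate
Conditions: Pd(PPh3)4 (10 mol %), degassed DMF, 95 °C, argon
Reagents that add atoms: none
Why: Stille cross-coupling, in which zerovalent palladium inserts into the aryl C–Br bond, the prenyl group is transferred from tin, and reductive elimination at the less hindered primary terminus of the allylpalladium intermediate should give the linear 3-methylbut-2-enyl arene under neutral conditions that leave the aryl acetates and the chromone untouched.

Step 7
Reactants: 10 3-[2,4-diacetoxy-5-(3-methylbut-2-enyl)phenyl]-7-methoxy-4-oxo-4H-chromen-5-yl acetate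
Product: 11 Isopoegin B, 3-[2,4-dihydroxy-5-(3-methylbut-2-enyl)phenyl]-5-hydroxy-7-methoxychromen-4-one
Conditions: K2CO3 (0.3 equiv), MeOH, 0 °C → rt, argon; aq NH4Cl work-up
Reagents that add atoms: none
Why: Carbonate-catalysed transesterification of the aryl acetates by methanol (Zemplén-type deacetylation) should free the three phenols without acid, so that the prenyl group cannot cyclise onto the neighbouring 4'-OH to form a chroman.

**Compound list**

1 | 1-(2,6-dihydroxy-4-methoxyphenyl)ethanone | CC(=O)c1c(O)cc(OC)cc1O | starting material
2 | 1-[2-hydroxy-4-methoxy-6-(methoxymethoxy)phenyl]ethanone | CC(=O)c1c(O)cc(OC)cc1OCOC | intermediate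
3 | 5-bromo-2,4-dihydroxybenzaldehyde | O=Cc1cc(Br)c(O)cc1O | starting material
4 | 5-bromo-2,4-bis(methoxymethoxy)benzaldehyde | O=Cc1cc(Br)c(OCOC)cc1OCOC | intermediate
5 | (E)-3-[5-bromo-2,4-bis(methoxymethoxy)phenyl]-1-[2-hydroxy-4-methoxy-6-(methoxymethoxy)phenyl]prop-2-en-1-one | COCOc1cc(OC)cc(O)c1C(=O)/C=C/c1cc(Br)c(OCOC)cc1OCOC | intermediate
6 | 2-[5-bromo-2,4-bis(methoxymethoxy)phenyl]-1-[2-hydroxy-4-methoxy-6-(methoxymethoxy)phenyl]-3,3-dimethoxypropan-1-one (racemic) | COCOc1cc(OC)cc(O)c1C(=O)C(c1cc(Br)c(OCOC)cc1OCOC)C(OC)OC | intermediate
7 | 3-(5-bromo-2,4-dihydroxyphenyl)-5-hydroxy-7-methoxychromen-4-one | COc1cc(O)c2c(=O)c(-c3cc(Br)c(O)cc3O)coc2c1 | intermediate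
8 | 3-(2,4-diacetoxy-5-bromophenyl)-7-methoxy-4-oxo-4H-chromen-5-yl acetate | COc1cc(OC(C)=O)c2c(=O)c(-c3cc(Br)c(OC(C)=O)cc3OC(C)=O)coc2c1 | intermediate
9 | tributyl(3-methylbut-2-enyl)stannane | CCCC[Sn](CCCC)(CCCC)CC=C(C)C | starting material
10 | 3-[2,4-diacetoxy-5-(3-methylbut-2-enyl)phenyl]-7-methoxy-4-oxo-4H-chromen-5-yl acetate | COc1cc(OC(C)=O)c2c(=O)c(-c3cc(CC=C(C)C)c(OC(C)=O)cc3OC(C)=O)coc2c1 | intermediate
11 | Isopoegin B, 3-[2,4-dihydroxy-5-(3-methylbut-2-enyl)phenyl]-5-hydroxy-7-methoxychromen-4-one | COc1cc(O)c2c(=O)c(-c3cc(CC=C(C)C)c(O)cc3O)coc2c1 | target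

**Step count**

Total: 7 steps. Longest linear sequence: 6 steps (steps 1, 3, 4, 5, 6, 7 from compound 1; equally steps 2 to 7 from compound 3).

**Steps most likely to fail, with fallbacks**

Step 4 (oxidative aryl shift and ring closure). The ring A phenol may attack the thallated carbon before the aryl group migrates (aurone-type closure). The nitric acid set free may also strip MOM groups early, after which trivalent thallium can oxidise the freed resorcinol ring or the ring B phenol can close a five-membered ring onto the acetal. The fallback gives up the oxidative shift and forms the C3–C1' bond by cross-coupling, setting out from ketone 2. Condensation with Me2NCH(OMe)2 (toluene, 90 °C) should give the enaminone (E)-3-(dimethylamino)-1-[2-hydroxy-4-methoxy-6-(methoxymethoxy)phenyl]prop-2-en-1-one F1. I2 in CHCl3 at rt should close and iodinate it to 3-iodo-7-methoxy-5-(methoxymethoxy)chromen-4-one F2. The ring B partner is prepared from purchased 4,6-dibromobenzene-1,3-diol F3, which MOMCl and iPr2NEt in CH2Cl2 convert into 1,5-dibromo-2,4-bis(methoxymethoxy)benzene F4. One bromine–lithium exchange (n-BuLi, 1.0 equiv, THF, −78 °C) and a quench with 2-isopropoxy-4,4,5,5-tetramethyl-1,3,2-dioxaborolane should then give 2-[5-bromo-2,4-bis(methoxymethoxy)phenyl]-4,4,5,5-tetramethyl-1,3,2-dioxaborolane F5. Suzuki–Miyaura coupling of F2 with F5 (PdCl2(dppf), K3PO4, dioxane/H2O, 50 °C) should be chemoselective, because the C–I bond of the electron-poor chromone undergoes oxidative addition far faster than the C–Br bond of the electron-rich ring. It should give 3-[5-bromo-2,4-bis(methoxymethoxy)phenyl]-7-methoxy-5-(methoxymethoxy)chromen-4-one F6. HCl in MeOH at 60 °C then removes the three MOM groups, and the route is rejoined at 7.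

Step 6 (Stille prenylation). The prenyl group may be transferred with allylic transposition, so that the new bond forms at the tertiary terminus. Oxidative addition into the hindered bromide may also be slow enough for protodebromination to compete. The fallback builds the prenyl group in two stages and sets out from triacetate 8. Stille coupling with allyltributylstannane (Pd(PPh3)4, DMF, 90 °C), which has no regiochemical ambiguity, should give 3-(2,4-diacetoxy-5-allylphenyl)-7-methoxy-4-oxo-4H-chromen-5-yl acetate F7. Olefin cross-metathesis with excess 2-methylbut-2-ene (second-generation Grubbs catalyst, CH2Cl2, 40 °C) should then turn the terminal alkene into the trisubstituted one, and the route is rejoined at 10.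

Step 3 (Claisen–Schmidt condensation). Under equilibrating hydroxide conditions the aldol addition to the electron-rich, ortho-substituted aldehyde may be slow and reversible. The phenoxide may also close onto the enone in an oxa-Michael reaction, or the aldehyde may be consumed by a Cannizzaro reaction. The fallback replaces the thermodynamic condensation by a kinetic, directed aldol addition followed by a separate elimination, and sets out from ketone 2. Double deprotonation with LiN(SiMe3)2 (2.2 equiv, THF, −78 °C) gives the phenoxide–enolate dianion, which should add irreversibly to aldehyde 4 to give, after an NH4Cl quench, 3-[5-bromo-2,4-bis(methoxymethoxy)phenyl]-3-hydroxy-1-[2-hydroxy-4-methoxy-6-(methoxymethoxy)phenyl]propan-1-one F8 (racemic). MsCl (1.1 equiv) and Et3N in CH2Cl2 at 0 °C should sulfonylate the secondary benzylic alcohol in preference to the chelated phenol, and E1cB loss of methanesulfonate then gives the E-enone, so the route is rejoined at 5.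

**Further compounds**

F1 | step 4 | (E)-3-(dimethylamino)-1-[2-hydroxy-4-methoxy-6-(methoxymethoxy)phenyl]prop-2-en-1-one | COCOc1cc(OC)cc(O)c1C(=O)/C=C/N(C)C
F2 | step 4 | 3-iodo-7-methoxy-5-(methoxymethoxy)chromen-4-one | COCOc1cc(OC)cc2occ(I)c(=O)c12
F3 | step 4 | 4,6-dibromobenzene-1,3-diol (purchased) | Oc1cc(O)c(Br)cc1Br
F4 | step 4 | 1,5-dibromo-2,4-bis(methoxymethoxy)benzene | COCOc1cc(OCOC)c(Br)cc1Br
F5 | step 4 | 2-[5-bromo-2,4-bis(methoxymethoxy)phenyl]-4,4,5,5-tetramethyl-1,3,2-dioxaborolane | COCOc1cc(OCOC)c(B2OC(C)(C)C(C)(C)O2)cc1Br
F6 | step 4 | 3-[5-bromo-2,4-bis(methoxymethoxy)phenyl]-7-methoxy-5-(methoxymethoxy)chromen-4-one | COCOc1cc(OC)cc2occ(-c3cc(Br)c(OCOC)cc3OCOC)c(=O)c12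
F7 | step 6 | 3-(2,4-diacetoxy-5-allylphenyl)-7-methoxy-4-oxo-4H-chromen-5-yl acetate | COc1cc(OC(C)=O)c2c(=O)c(-c3cc(CC=C)c(OC(C)=O)cc3OC(C)=O)coc2c1
F8 | step 3 | 3-[5-bromo-2,4-bis(methoxymethoxy)phenyl]-3-hydroxy-1-[2-hydroxy-4-methoxy-6-(methoxymethoxy)phenyl]propan-1-one (racemic) | COCOc1cc(OC)cc(O)c1C(=O)CC(O)c1cc(Br)c(OCOC)cc1OCOC
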